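**Plan**

- Numbering: oxolane O1–C2–C3–C4–C5; ring A (3,4,5-trimethoxyphenyl) on C2; C6 (the CH2OH carbon) on C3; C7 (the CH2 joined to ring B, 3,4-dimethoxyphenyl) on C4.
- Enabling feature: C5–C4–C7 is a three-carbon unit on O1, with C4 bonded to ring carbon C3 and C7 to ring B. It can therefore be an O-allyl group whose C4=C7 double bond accepts a C3 radical at C4 and an aryl group at C7.
- Retrosynthesis: cut O–Si first, then C3–C4 and C7–ring B together, then C3–I, then O1–C2 (benzylic ether from an epoxide), then the epoxide C–O bonds.
- Forward: C2–C3–C6 and ring A come from 3,4,5-trimethoxycinnamic acid; O1–C5–C4=C7 is added as allyl alcohol at C2; the only ring (the oxolane) closes in the nickel step that also attaches ring B.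
- Stereochemistry: C2 comes from a Sharpless epoxidation (D-tartrate) followed by inversion on epoxide opening. C3 and C4 are set by C2 in the chair-like 5-exo radical closure, and the C–I configuration is erased there.

Key step: step 7

Remark (assumption): the arylzinc bromide is prepared and titrated as a THF solution and used as such; it is treated as the product of its own step.

**Step 1**
Reactants: 1 (E)-3-(3,4,5-trimethoxyphenyl)prop-2-enoic acid (3,4,5-trimethoxycinnamic acid)
Product: 3 (E)-3-(3,4,5-trimethoxyphenyl)prop-2-en-1-ol, via mixed ethyl carbonic anhydride 2 (not isolated)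
Conditions: ClCO2Et (1.1 equiv), Et3N (1.1 equiv), THF, −10 °C; filter; NaBH4 (3 equiv), THF/H2O, 0 °C
Reagents that add atoms: ethyl chloroformate, CCOC(=O)Cl (its atoms are held in intermediate 2 only and leave again on reduction)
Why: Mixed-anhydride activation followed by borohydride reduction is the standard one-flask conversion of cinnamic acids into cinnamyl alcohols: NaBH4 attacks the activated acyl carbon and the derived aldehyde in the 1,2 sense and leaves the conjugated E-alkene and the aryl ethers alone, so no stereocentre is involved.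

**Step 2**
Reactants: 3 (E)-3-(3,4,5-trimethoxyphenyl)prop-2-en-1-ol
Product: 4 [(2R,3R)-3-(3,4,5-trimethoxyphenyl)oxiran-2-yl]methanol
Conditions: Ti(OiPr)4 (10 mol %), D-(−)-diisopropyl tartrate (14 mol %), t-BuOOH (2 equiv, isooctane), 4 Å MS, CH2Cl2, −20 °C
Reagents that add atoms: tert-butyl hydroperoxide, CC(C)(C)OO
Why: Sharpless asymmetric epoxidation of an E-allylic alcohol, in which the titanium–D-tartrate catalyst delivers the peroxide oxygen to one alkene face and sets both new centres as (2R,3R); ring A is electronically close to phenyl because its two meta methoxy groups offset the para one, so the benzylic epoxide should be about as robust as 3-phenylglycidol under the sieve-buffered catalytic conditions.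

**Step 3**
Reactants: 4 [(2R,3R)-3-(3,4,5-trimethoxyphenyl)oxiran-2-yl]methanol; 5 prop-2-en-1-ol (allyl alcohol)
Product: 6 (2R,3S)-3-(prop-2-en-1-yloxy)-3-(3,4,5-trimethoxyphenyl)propane-1,2-diol
Conditions: Ti(OiPr)4 (1.5 equiv), 5 as solvent, 50 °C; aqueous work-up
Reagents that add atoms: none
Why: Titanium-mediated C3-selective opening of a 2,3-epoxy alcohol (Sharpless-type): held on titanium through its alkoxide and epoxide oxygens, the substrate is attacked by allyl alcohol at the benzylic C3 from the side opposite the breaking C–O bond, which inverts that carbon to S and leaves the carbinol carbon R, while the excess of 5 crowds isopropoxide off titanium.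

**Step 4**
Reactants: 6 (2R,3S)-3-(prop-2-en-1-yloxy)-3-(3,4,5-trimethoxyphenyl)propane-1,2-diol
Product: 7 (2R,3S)-1-[(tert-butyldimethylsilyl)oxy]-3-(prop-2-en-1-yloxy)-3-(3,4,5-trimethoxyphenyl)propan-2-ol
Conditions: TBSCl (1.05 equiv), imidazole, CH2Cl2, 0 °C
Reagents that add atoms: tert-butyldimethylsilyl chloride, CC(C)(C)[Si](C)(C)Cl
Why: Imidazole-promoted silyl ether formation discriminates the unhindered primary hydroxyl from the secondary one flanked by two branched carbons, and no stereocentre is touched.

**Step 5**
Reactants: 7 (2R,3S)-1-[(tert-butyldimethylsilyl)oxy]-3-(prop-2-en-1-yloxy)-3-(3,4,5-trimethoxyphenyl)propan-2-ol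
Product: 8 tert-butyl{[(2S,3S)-2-iodo-3-(prop-2-en-1-yloxy)-3-(3,4,5-trimethoxyphenyl)propyl]oxy}dimethylsilane
Conditions: PPh3, I2, imidazole, toluene, 60 °C
Reagents that add atoms: iodine, II
Why: Appel iodination: the secondary alcohol becomes an alkoxyphosphonium ion that iodide displaces with inversion to give the (2S) iodide, imidazole keeps the medium non-acidic for the silyl and allyl ethers, and the configuration at this carbon is of no consequence because it becomes a radical centre in step 7.

**Step 6**
Reactants: 9 4-bromo-1,2-dimethoxybenzene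
Product: 11 (3,4-dimethoxyphenyl)zinc bromide, via (3,4-dimethoxyphenyl)magnesium bromide 10 (not isolated)
Conditions: Mg turnings, LiCl, THF, 25 °C; then ZnBr2 (1.05 equiv), THF, 0 °C
Reagents that add atoms: magnesium, [Mg] (held in intermediate 10 only); zinc dibromide, Br[Zn]Br
Why: Magnesium insertion into the aryl bromide (Grignard formation, accelerated by LiCl) followed by transmetalation with ZnBr2 gives an arylzinc halide that tolerates the ethers of 8 and hands its aryl group to nickel in a Negishi-type manifold.

**Step 7**
Reactants: 8 tert-butyl{[(2S,3S)-2-iodo-3-(prop-2-en-1-yloxy)-3-(3,4,5-trimethoxyphenyl)propyl]oxy}dimethylsilane; 11 (3,4-dimethoxyphenyl)zinc bromide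
Product: 14 tert-butyl{[(2R,3S,4S)-4-[(3,4-dimethoxyphenyl)methyl]-2-(3,4,5-trimethoxyphenyl)oxolan-3-yl]methoxy}dimethylsilane, via secondary C3 radical 12 (not isolated), via ring-closed primary C7 radical 13 (not isolated)
Conditions: NiCl2(DME) (10 mol %), 4,4'-di-tert-butyl-2,2'-bipyridine (12 mol %), 11 (2 equiv, THF solution), DMA, 25 °C
Reagents that add atoms: none
Why: Zerovalent or monovalent nickel carrying the bipyridine abstracts iodine from 8 to give the secondary C3 radical 12, so either C–I epimer converges; 12 adds to the internal alkene carbon C4 and closes the oxolane ring (O1–C5) in the 5-exo-trig mode, giving the primary C7 radical 13. Radical 13 is captured by the aryl–nickel species that the divalent nickel halide forms with 11 by transmetalation, and reductive elimination from the resulting trivalent alkyl(aryl)nickel makes the C7–ring B bond and returns monovalent nickel. The closest known reaction type is the nickel-catalysed tandem radical cyclization/Negishi arylation of secondary alkyl iodides that carry a 1,6-related alkene, β-alkoxy iodides of this kind included. C3 and C4 are both set in the ring closure by the chair-like transition state of 5-hexenyl radical cyclizations: ring A on C2 sits pseudo-equatorial, which places C7 trans to it, and the silyloxymethyl group on the radical carbon turns away from ring A and ends cis to C7 (2,3-trans, 3,4-cis). The step needs ring closure to outrun capture of 12 by nickel; the ether oxygen in the tether and the unhindered terminal alkene make the unimolecular closure fast against bimolecular capture at catalytic nickel concentration, whereas the ring-closed radical 13 is primary and couples readily. The silyl ether, the ring ether and the five methoxy groups are inert to the arylzinc reagent.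

**Step 8**
Reactants: 14 tert-butyl{[(2R,3S,4S)-4-[(3,4-dimethoxyphenyl)methyl]-2-(3,4,5-trimethoxyphenyl)oxolan-3-yl]methoxy}dimethylsilane
Product: 15 [(2R,3S,4S)-4-[(3,4-dimethoxyphenyl)methyl]-2-(3,4,5-trimethoxyphenyl)oxolan-3-yl]methanol
Conditions: Bu4NF (1.2 equiv), THF, 0 °C → rt
Reagents that add atoms: none
Why: Fluoride-driven cleavage of the Si–O bond (formation of the strong Si–F bond) frees the primary alcohol without touching the oxolane, the aryl methyl ethers or any of the three stereocentres.

**Compound list**

1 | (E)-3-(3,4,5-trimethoxyphenyl)prop-2-enoic acid | COc1cc(/C=C/C(=O)O)cc(OC)c1OC | starting material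
2 | ethyl carbonic (E)-3-(3,4,5-trimethoxyphenyl)prop-2-enoic anhydride | CCOC(=O)OC(=O)/C=C/c1cc(OC)c(OC)c(OC)c1 | intermediate
3 | (E)-3-(3,4,5-trimethoxyphenyl)prop-2-en-1-ol | COc1cc(/C=C/CO)cc(OC)c1OC | intermediate
4 | [(2R,3R)-3-(3,4,5-trimethoxyphenyl)oxiran-2-yl]methanol | OC[C@H]1O[C@@H]1c1cc(OC)c(OC)c(OC)c1 | intermediate
5 | prop-2-en-1-ol (allyl alcohol) | C=CCO | starting material
6 | (2R,3S)-3-(prop-2-en-1-yloxy)-3-(3,4,5-trimethoxyphenyl)propane-1,2-diol | C=CCO[C@@H](c1cc(OC)c(OC)c(OC)c1)[C@H](O)CO | intermediate
7 | (2R,3S)-1-[(tert-butyldimethylsilyl)oxy]-3-(prop-2-en-1-yloxy)-3-(3,4,5-trimethoxyphenyl)propan-2-ol | C=CCO[C@@H](c1cc(OC)c(OC)c(OC)c1)[C@H](O)CO[Si](C)(C)C(C)(C)C | intermediate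
8 | tert-butyl{[(2S,3S)-2-iodo-3-(prop-2-en-1-yloxy)-3-(3,4,5-trimethoxyphenyl)propyl]oxy}dimethylsilane | C=CCO[C@@H](c1cc(OC)c(OC)c(OC)c1)[C@@H](I)CO[Si](C)(C)C(C)(C)C | intermediate
9 | 4-bromo-1,2-dimethoxybenzene | COc1ccc(Br)cc1OC | starting material
10 | (3,4-dimethoxyphenyl)magnesium bromide | COc1ccc([Mg]Br)cc1OC | intermediate
11 | (3,4-dimethoxyphenyl)zinc bromide | COc1ccc([Zn]Br)cc1OC | intermediate
12 | secondary C3 radical: 8 with the iodine replaced by an unpaired electron, benzylic carbon configured as in 8 | C=CCO[C@@H](c1cc(OC)c(OC)c(OC)c1)[CH]CO[Si](C)(C)C(C)(C)C | intermediate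
13 | primary C7 radical: 14 without ring B, the unpaired electron on C7, ring configuration (2R,3S,4S) as in 14 | [CH2][C@@H]1CO[C@@H](c2cc(OC)c(OC)c(OC)c2)[C@@H]1CO[Si](C)(C)C(C)(C)C | intermediate
14 | tert-butyl{[(2R,3S,4S)-4-[(3,4-dimethoxyphenyl)methyl]-2-(3,4,5-trimethoxyphenyl)oxolan-3-yl]methoxy}dimethylsilane | COc1ccc(C[C@@H]2CO[C@@H](c3cc(OC)c(OC)c(OC)c3)[C@@H]2CO[Si](C)(C)C(C)(C)C)cc1OC | intermediate
15 | [(2R,3S,4S)-4-[(3,4-dimethoxyphenyl)methyl]-2-(3,4,5-trimethoxyphenyl)oxolan-3-yl]methanol | COc1ccc(C[C@@H]2CO[C@@H](c3cc(OC)c(OC)c(OC)c3)[C@@H]2CO)cc1OC | target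

**Step count and risks**

Total step count: 8. Longest linear sequence: 7 (steps 1–5, 7 and 8, from acid 1); step 6 is a one-step side branch.

Steps most likely to fail:

1. Step 7. What may go wrong: nickel captures the secondary radical before ring closure (arylation at C3, or loss of the allyloxy group by β-elimination from an alkylnickel), or facial discrimination at C4 in the ring closure is insufficient. Fallback: the two events are separated. Setting out from 8, an iodine-atom-transfer radical cyclization without any transition metal (Et3B, trace air, benzene, 0–25 °C) should proceed through the same chair-like 5-exo closure, with the chain carried by iodine transfer from 8 to the primary radical. It should give the ring-closed primary iodide tert-butyl{[(2R,3S,4S)-4-(iodomethyl)-2-(3,4,5-trimethoxyphenyl)oxolan-3-yl]methoxy}dimethylsilane F1, which can be freed of its diastereomers by chromatography. Ring B is then attached by an iron-catalysed Kumada-type coupling of F1 with the Grignard reagent 10 (FeCl3 5 mol %, TMEDA, THF, 0 °C, slow addition), which comes back to the route at 14.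

2. Step 5. What may go wrong: elimination towards the enol ether, or neighbouring-group participation by ring A or an ether oxygen, during displacement at a hindered carbinol carbon flanked by two oxygen-bearing carbons at 60 °C. Fallback: activation and displacement are decoupled and run cold. Setting out from 7, Tf2O and pyridine in CH2Cl2 at −20 °C should give (2R,3S)-1-[(tert-butyldimethylsilyl)oxy]-3-(prop-2-en-1-yloxy)-3-(3,4,5-trimethoxyphenyl)propan-2-yl trifluoromethanesulfonate F2. This is not stored but treated at once with Bu4NI in toluene at −20 to 0 °C; displacement with inversion comes back to the route at 8. Partial epimerization at the C–I carbon would not matter, since both epimers give radical 12.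

3. Step 3. What may go wrong: attack by the neutral alcohol is sluggish, so that isopropoxide transfer, attack at the carbinol carbon, or partial ionization at the benzylic carbon (eroding the configuration of the future C2) compete. Fallback: the oxygen is introduced as a carboxylate and the allyl group is added afterwards.
   - Setting out from 4, Ti(OiPr)4 and benzoic acid in CH2Cl2 at room temperature (a fast, C3-selective, invertive opening) should give (1S,2R)-2,3-dihydroxy-1-(3,4,5-trimethoxyphenyl)propyl benzoate F3.
   - The crude diol is capped at once (2,2-dimethoxypropane, pyridinium p-toluenesulfonate, acetone) as (S)-[(4R)-2,2-dimethyl-1,3-dioxolan-4-yl](3,4,5-trimethoxyphenyl)methyl benzoate F4, to forestall benzoyl migration.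
   - Methanolysis (K2CO3, MeOH) gives (S)-[(4R)-2,2-dimethyl-1,3-dioxolan-4-yl](3,4,5-trimethoxyphenyl)methanol F5.
   - Williamson etherification (NaH, allyl bromide, DMF, 0 °C) gives (4R)-2,2-dimethyl-4-[(S)-(prop-2-en-1-yloxy)(3,4,5-trimethoxyphenyl)methyl]-1,3-dioxolane F6.
   - Aqueous acetic acid at 40 °C removes the acetonide and comes back to the route at 6.

**Further compounds**

F1 | step 7 | tert-butyl{[(2R,3S,4S)-4-(iodomethyl)-2-(3,4,5-trimethoxyphenyl)oxolan-3-yl]methoxy}dimethylsilane | IC[C@@H]1CO[C@@H](c2cc(OC)c(OC)c(OC)c2)[C@@H]1CO[Si](C)(C)C(C)(C)C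
F2 | step 5 | (2R,3S)-1-[(tert-butyldimethylsilyl)oxy]-3-(prop-2-en-1-yloxy)-3-(3,4,5-trimethoxyphenyl)propan-2-yl trifluoromethanesulfonate | C=CCO[C@@H](c1cc(OC)c(OC)c(OC)c1)[C@H](OS(=O)(=O)C(F)(F)F)CO[Si](C)(C)C(C)(C)C
F3 | step 3 | (1S,2R)-2,3-dihydroxy-1-(3,4,5-trimethoxyphenyl)propyl benzoate | O=C(O[C@@H](c1cc(OC)c(OC)c(OC)c1)[C@H](O)CO)c1ccccc1
F4 | step 3 | (S)-[(4R)-2,2-dimethyl-1,3-dioxolan-4-yl](3,4,5-trimethoxyphenyl)methyl benzoate | O=C(O[C@@H](c1cc(OC)c(OC)c(OC)c1)[C@H]1COC(C)(C)O1)c1ccccc1
F5 | step 3 | (S)-[(4R)-2,2-dimethyl-1,3-dioxolan-4-yl](3,4,5-trimethoxyphenyl)methanol | O[C@@H](c1cc(OC)c(OC)c(OC)c1)[C@H]1COC(C)(C)O1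
F6 | step 3 | (4R)-2,2-dimethyl-4-[(S)-(prop-2-en-1-yloxy)(3,4,5-trimethoxyphenyl)methyl]-1,3-dioxolane | C=CCO[C@@H](c1cc(OC)c(OC)c(OC)c1)[C@H]1COC(C)(C)O1
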